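## Structural features

The target is a depside: two benzene rings, ring A (the acyl part) and ring B (the phenol part), joined by a single aryl ester bond from the carboxyl carbon on C1' to O4. There is no other ring, no chain longer than a methyl ester and no stereocenter, so no stereocenters stand next to each other. Ring B is hexasubstituted: CO2Me on C1, a free hydroxyl on C2 (hydrogen-bonded to the ester), methyl on C3, the acylated oxygen on C4, and methyls on C5 and C6. Ring A is also hexasubstituted: the carboxyl on C1', OMe on C2', methyl on C3', a free hydroxyl on C4', chlorine on C5' and methyl on C6'. The ester is flanked by four ortho substituents (C2'-OMe, C6'-Me, C3-Me, C5-Me). Making it from an acid and a phenol is therefore the real difficulty, together with telling four phenolic oxygens apart (two free, one methylated, one acylated). Fragile groups are the aryl ester (acyl transfer under alkoxide or hydroxide), the aryl chloride (reducing conditions), the electron-rich phenols (oxidants) and any acid-labile acetal placed on O4'. The key step uses the 1,3-relationship of O2 and O4 on ring B with the C3 methyl between them: C2 and its oxygen come from a ketene carbonyl, C3 and C4 from an oxygen-substituted propyne that already carries the ring A acyl group, and C1, C6 and C5 from an alkenyl diazoketone. Ring B is thus formed with O2 free and O4 acylated.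

## Logic of the disconnections

**19 to 18.** The O4'–CH2 bond of a methoxymethyl acetal is cut. A free O4'–H would compete with the carboxylate when the O–C(sp) bond is made and would add to the ketene later. The cut adds no skeletal simplicity but leaves the carboxylate as the only nucleophile of ring A. The forward step needs acid mild enough to spare the depside ester.

**18 to 13 and 8.** Ring B is opened at C1–C2, C2–C3 and C4–C5, and C5–C6 is traced back to a C2–C6 bond in an acyclic diazoketone. The cut is made here because the 2-hydroxy-3-methyl-4-acyloxy pattern is what a vinylketene and an oxygen-bearing alkyne give. A hexasubstituted arene is reduced to a six-carbon chain and a three-carbon alkyne, and the crowded ester is not made at this stage at all. The forward step must generate the ketene in the presence of 8, join the two with the right orientation, and tolerate heat.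

**8 to 5 and 7.** The O–C(sp) bond of the ynol ester is cut. The crowded C–O bond is thereby made at a linear carbon before either ortho methyl of ring B exists. This separates the ring A acid from a three-carbon unit. The forward step needs a dry carboxylate as the only nucleophile and a non-acidic isolation.

**7 to 6.** The C(sp)–I bond is cut, which leads back to a commercial silylalkyne. The forward step needs an electrophilic trivalent-iodine reagent that takes the alkynyl group from silicon.

**5 to 4, 3, 2 and 1.** Only heteroatom bonds are cut: the ester O–CH3 bond, the O2'–CH3 bond, the O4'–acetal bond and the C5'–Cl bond. Compound 1 already has the carbon skeleton and oxygen pattern of ring A. The order matters: chlorination while both phenols are free and one ring position is open, then differentiation of the phenols through the hydrogen bond, and hydrolysis of the hindered ester last.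

**13 to 12 and 11.** The C5=N2 bond and then the C5–C(O)CF3 bond are cut, because direct diazo transfer to a simple ketone fails without an activating acyl group. The precursor becomes a plain enone ester. The forward step needs kinetic enolization at the ethyl CH2 (C5) and not at the vinylogous methyl on C6.

**11 to 9 and 10.** The C1=C6 double bond is cut to a 1,2-diketone and a stabilized ylide, both commercial. The forward step must choose the acetyl carbonyl of 9 over the propionyl carbonyl and give the E-alkene.

## Other disconnections considered

**Alternative 1:** Ring A is built on a ring B phenol by cutting the ester C–O bond and the ring A bond C1'–C6'. The product would be the benzyl-protected, 5'-deschloro, 2'-O-desmethyl depside A1. In the forward step the diketo-dioxinone A2 is heated with the 2-O-benzyl ring B phenol A3. The dioxinone fragments to acylketene A4, which O4 captures to give the triketo aryl ester A5. Aldol closure between C1' and C6' and loss of water then aromatize ring A.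

- In its favour: the acylating agent is a small, linear, very electrophilic ketene, so the hindered phenol is acylated without a steric contest. This is the same idea as in the chosen plan (crowded C–O bond made at a non-tetrahedral, unhindered carbon), and here it rests on an established reaction type, which makes it the better of the two on precedent.
- Against it: A1 carries neither the chlorine nor the 2'-O-methyl group. Methylating the hindered, hydrogen-bonded O2' in the presence of the more reactive O4' needs a further protection, and the base needed would endanger the depside ester. Ring B must still be made separately and benzylated on its less reactive oxygen. Debenzylation by hydrogenolysis after chlorination would put the aryl chloride at risk.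
- Comparison: structurally it delivers the wrong oxidation pattern on ring A, mechanistically it is the more secure, and in step economy it is clearly the longest of the four plans.

**Alternative 2:** Ring B is cut at C1–C6 and C3–C4 at the cyclohexane-1,3-dione oxidation level. Sodium methoxide would add methyl 3-oxopentanoate A7 to methyl tiglate A8 (Michael), and the ketone α-carbon would then close onto the tiglate ester (Dieckmann) to give dione A6 as a mixture of stereoisomers that do not matter. Dehydrogenation would give phenol A9, and esterification of O4 with acid 5 would give 18.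

- In its favour: the materials are the cheapest, every step is a known reaction type, and the regiochemistry of ring B is unambiguous. In precedent it is the better plan. In step count it is also better: about eight steps against eleven.
- Against it: conjugate addition to an α,β-disubstituted enoate is slow and reversible, and aromatizing a fully substituted dione needs a separate oxidation. Above all, the four-fold ortho-substituted ester must be made at the end by joining two hindered partners. The usual mixed-anhydride activation is acidic and would not suit the acetal on O4'.
- Comparison: the chosen plan trades known chemistry for a route that never forms the ester at a crowded centre and never has to tell O2 from O4 on ring B. Alternative 2 is kept as the fallback for the key step.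

**Alternative 3:** Ring A is cut at C1'–C2' and C5'–C6'. The but-2-ynoate A11 of phenol A9 would react with diene A12 in a (4+2) cycloaddition. Loss of methanol and of the silyl group on work-up would give the 5'-deschloro depside A10, and chlorination at C5', the only free ring position, would finish the synthesis.

- In its favour: the ester is made from an unhindered alkynoic acid. The diene places OMe on C2' and OH on C4' without any protecting group on ring A. The route would be about seven steps, so it is better than the chosen plan in step economy and equal to it in how it avoids the hindered esterification.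
- Against it: a β-methyl ynoate is a slow dienophile. The bond C1'–C2' joins a fully substituted ketene-acetal terminus to the alkyne carbon next to a bulky aryl ester. The free O2–H of A11 can protonate or desilylate A12. The chlorination comes last, on a molecule with two electron-rich rings, where ipso attack on ring B is possible.
- Comparison: the chosen plan fixes chlorine and the oxygen pattern of ring A early, on a commercial arene, and builds ring B and its oxygen differentiation in one step. Alternative 3 relies on a known ring-forming reaction but on an untested, congested substrate pairing.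

Key step: step 10

## Route

Remark on the chemistry: anions formed by simple deprotonation of a numbered compound (phenoxide, carboxylate, enolate) are treated as its reacting form and carry no number. Ring A atoms are primed (C1' bears the carboxyl carbon) and ring B atoms unprimed (C1 bears CO2Me).

Step 1
Reactants: 1 atraric acid (methyl 2,4-dihydroxy-3,6-dimethylbenzoate)
Product: 2 methyl 3-chloro-4,6-dihydroxy-2,5-dimethylbenzoate
Conditions: NCS (1.05 equiv), MeCN, 0 → 20 °C
Reagents that add atoms: N-chlorosuccinimide, O=C1CCC(=O)N1Cl
Why: Electrophilic aromatic chlorination; the only unsubstituted ring carbon (C5') is ortho to one hydroxyl and para to the other, so one equivalent should chlorinate there only, and solid NCS avoids sulfuryl chloride and its gases.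

Step 2
Reactants: 2 methyl 3-chloro-4,6-dihydroxy-2,5-dimethylbenzoate
Product: 3 methyl 3-chloro-6-hydroxy-4-(methoxymethoxy)-2,5-dimethylbenzoate
Conditions: CH2(OMe)2, AcCl, ZnBr2 (cat.), PhMe, 20 °C; then 2, i-Pr2NEt, 0 → 20 °C; aq. NH4Cl quench
Reagents that add atoms: dimethoxymethane, COCOC (its CH2OCH3 group is delivered as chloromethyl methyl ether, COCCl, formed in the flask with acetyl chloride)
Why: Williamson-type O-alkylation; the hydroxyl ortho to the ester (O2') is held in a hydrogen bond to the carbonyl while the hydroxyl para to it (O4') is the more acidic, so O4' should be alkylated alone, and the chloromethyl ether is made and destroyed in solution so that it is never handled neat.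

Step 3
Reactants: 3 methyl 3-chloro-6-hydroxy-4-(methoxymethoxy)-2,5-dimethylbenzoate
Product: 4 methyl 3-chloro-6-methoxy-4-(methoxymethoxy)-2,5-dimethylbenzoate
Conditions: MeI, K2CO3, DMF, 40 °C
Reagents that add atoms: iodomethane, CI
Why: Williamson etherification of the remaining chelated phenol; carbonate in DMF should break the hydrogen bond and iodomethane is small enough for the flanked oxygen, while the acetal and the ester are inert.

Step 4
Reactants: 4 methyl 3-chloro-6-methoxy-4-(methoxymethoxy)-2,5-dimethylbenzoate
Product: 5 3-chloro-6-methoxy-4-(methoxymethoxy)-2,5-dimethylbenzoic acid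
Conditions: KOH, DMSO–H2O, 90 °C; then aq. KHSO4 to pH 3, 0 °C
Reagents that add atoms: potassium hydroxide, [K+].[OH-]
Why: Saponification; poorly solvated hydroxide in wet DMSO should attack even a di-ortho-substituted methyl benzoate, base leaves the acetal, the aryl ether and the aryl chloride alone, and a brief cold acidification should not open the acetal.

Step 5
Reactants: 6 1-(trimethylsilyl)propyne
Product: 7 phenyl(prop-1-yn-1-yl)iodonium trifluoromethanesulfonate
Conditions: PhI(OAc)2, Tf2O, CH2Cl2, 0 °C; then 6, 0 → 20 °C; precipitation with Et2O
Reagents that add atoms: (diacetoxyiodo)benzene, CC(=O)OI(OC(C)=O)c1ccccc1; trifluoromethanesulfonic anhydride, O=S(=O)(OS(=O)(=O)C(F)(F)F)C(F)(F)F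
Why: Silicon-to-iodine exchange at an alkynylsilane; the diacetate and triflic anhydride form an oxo-bridged trivalent-iodine bis(triflate) that takes the alkynyl group from silicon, a standard entry to alkynyl(aryl)iodonium triflates that avoids tin and cyanide reagents.

Step 6
Reactants: 5 3-chloro-6-methoxy-4-(methoxymethoxy)-2,5-dimethylbenzoic acid; 7 phenyl(prop-1-yn-1-yl)iodonium trifluoromethanesulfonate
Product: 8 prop-1-yn-1-yl 3-chloro-6-methoxy-4-(methoxymethoxy)-2,5-dimethylbenzoate
Conditions: NaH, THF, 0 °C; then 7, CH2Cl2, −40 → 20 °C; rapid filtration through neutral alumina, used at once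
Reagents that add atoms: none
Why: O-Alkynylation of a carboxylate by an alkynyliodonium salt; the carboxylate adds to the methyl-bearing β-carbon, iodobenzene leaves and a 1,2-shift gives the alkynyl ester, as known for alkynyl benzoates. The attack is on a linear sp carbon, so the two ortho substituents of the acid should matter little.

Step 7
Reactants: 9 pentane-2,3-dione; 10 methyl (triphenylphosphoranylidene)acetate
Product: 11 methyl (E)-3-methyl-4-oxohex-2-enoate
Conditions: PhMe, 20 → 50 °C; chromatography
Reagents that add atoms: none
Why: Wittig olefination with a stabilized ylide; the carbonyls of a 1,2-diketone are activated, the acetyl carbonyl is the less hindered and should react first, and the stabilized ylide should give the E-alkene with the ester trans to the acyl group.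

Step 8
Reactants: 11 methyl (E)-3-methyl-4-oxohex-2-enoate
Product: 12 methyl (E)-7,7,7-trifluoro-3,5-dimethyl-4,6-dioxohept-2-enoate
Conditions: LiN(SiMe3)2, THF, −78 °C; CF3CO2CH2CF3, −78 °C; aq. HCl work-up, crude product used directly
Reagents that add atoms: 2,2,2-trifluoroethyl trifluoroacetate, FC(F)(F)COC(=O)C(F)(F)F
Why: Kinetic enolization at the ethyl CH2 followed by Claisen-type C-trifluoroacetylation; the hindered amide base at low temperature should take the ketone α'-proton before the vinylogous methyl protons, and the E-geometry keeps the enolate away from its own ester.

Step 9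
Reactants: 12 methyl (E)-7,7,7-trifluoro-3,5-dimethyl-4,6-dioxohept-2-enoate
Product: 13 methyl (E)-5-diazo-3-methyl-4-oxohex-2-enoate
Conditions: 4-AcNHC6H4SO2N3, Et3N, H2O (1 equiv), MeCN, 20 °C; kept cold, in solution and away from light
Reagents that add atoms: 4-acetamidobenzenesulfonyl azide, CC(=O)Nc1ccc(cc1)S(=O)(=O)N=[N+]=[N-]
Why: Detrifluoroacetylative diazo transfer; the diketone enolate adds to the sulfonyl azide and the adduct fragments with transfer of the trifluoroacetyl group to the sulfonamide nitrogen, leaving the α-diazo ketone. The amine base is mild enough for the enoate, and this azide is among the safer diazo-transfer reagents.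

Step 10
Reactants: 13 methyl (E)-5-diazo-3-methyl-4-oxohex-2-enoate; 8 prop-1-yn-1-yl 3-chloro-6-methoxy-4-(methoxymethoxy)-2,5-dimethylbenzoate
Product: 18 3-hydroxy-4-(methoxycarbonyl)-2,5,6-trimethylphenyl 3-chloro-6-methoxy-4-(methoxymethoxy)-2,5-dimethylbenzoate, via vinylketene 14 (not isolated), via alkenylcyclobutenone 15 (not isolated), via dienylketene 16 (not isolated), via cyclohexadienone 17 (not isolated)
Conditions: 13 (1.5 equiv, slow addition) to 8, hν (>300 nm, Pyrex-filtered Hg lamp or 365 nm LEDs), degassed ClCH2CH2Cl, 20 °C; then PhMe, 80 → 110 °C
Reagents that add atoms: none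
Why: Proposed new method: light expels dinitrogen from 13 and the alkenyl group shifts from the carbonyl carbon to the former diazo carbon (Wolff rearrangement, bond C5–C6), giving vinylketene 14. The methyl-bearing carbon of ynol ester 8, its nucleophilic end, bonds to the ketene carbonyl carbon and the acyloxy-bearing carbon to the ketene α-carbon, so that a (2+2) cycloaddition gives alkenylcyclobutenone 15 (bonds C2–C3 and C4–C5). On heating, 15 opens by four-electron electrocyclic cleavage to dienylketene 16, which closes ring B by a thermal disrotatory six-electron electrocyclization (bond C1–C2) to cyclohexadienone 17, and enolization of its β-keto ester gives phenol 18. The closest known reaction type is the second-generation Danheiser benzannulation of α-diazo enones with siloxyalkynes and with N-acyl or N-sulfonyl ynamides; an alkynyl carboxylate has not served as the ketene partner, and its acyloxy oxygen is a weaker donor, closest to the nitrogen of an electron-poor ynamide, which the ester-activated and more electrophilic ketene 14 should offset. Ring B, the only ring that remains, closes by electrocyclization, and the four-membered ring is transient. No stereocenter remains, because the quaternary carbon of 15 and C1 of 17 both end as sp2 ring atoms. The step needs regioselectivity in the (2+2) event, which the oxygen lone pair on C4 secures by making C3 the nucleophilic alkyne carbon, and it needs capture of 14 by 8 to outrun ketene dimerization, which slow addition of 13 to irradiated 8 should favour. The E-enoate keeps the ketene away from its own ester carbonyl and puts hydrogen, not the ester, on the inside of the electrocyclization.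

Step 11
Reactants: 18 3-hydroxy-4-(methoxycarbonyl)-2,5,6-trimethylphenyl 3-chloro-6-methoxy-4-(methoxymethoxy)-2,5-dimethylbenzoate
Product: 19 3-hydroxy-4-(methoxycarbonyl)-2,5,6-trimethylphenyl 3-chloro-4-hydroxy-6-methoxy-2,5-dimethylbenzoate (the target)
Conditions: HCl, MeOH–CH2Cl2, 0 → 25 °C
Reagents that add atoms: none
Why: Acid-catalysed acetal exchange with methanol; the depside ester is shielded by four ortho substituents and the methyl ester can only exchange with the same alcohol, so both should survive.

## Compound list

1 | atraric acid (methyl 2,4-dihydroxy-3,6-dimethylbenzoate) | COC(=O)c1c(C)cc(O)c(C)c1O | starting material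
2 | methyl 3-chloro-4,6-dihydroxy-2,5-dimethylbenzoate | COC(=O)c1c(C)c(Cl)c(O)c(C)c1O | intermediate
3 | methyl 3-chloro-6-hydroxy-4-(methoxymethoxy)-2,5-dimethylbenzoate | COC(=O)c1c(C)c(Cl)c(OCOC)c(C)c1O | intermediate
4 | methyl 3-chloro-6-methoxy-4-(methoxymethoxy)-2,5-dimethylbenzoate | COC(=O)c1c(C)c(Cl)c(OCOC)c(C)c1OC | intermediate
5 | 3-chloro-6-methoxy-4-(methoxymethoxy)-2,5-dimethylbenzoic acid | OC(=O)c1c(C)c(Cl)c(OCOC)c(C)c1OC | intermediate
6 | 1-(trimethylsilyl)propyne | CC#C[Si](C)(C)C | starting material
7 | phenyl(prop-1-yn-1-yl)iodonium trifluoromethanesulfonate | CC#C[I+]c1ccccc1.[O-]S(=O)(=O)C(F)(F)F | intermediate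
8 | prop-1-yn-1-yl 3-chloro-6-methoxy-4-(methoxymethoxy)-2,5-dimethylbenzoate | CC#COC(=O)c1c(C)c(Cl)c(OCOC)c(C)c1OC | intermediate
9 | pentane-2,3-dione | CCC(=O)C(C)=O | starting material
10 | methyl (triphenylphosphoranylidene)acetate | COC(=O)C=P(c1ccccc1)(c1ccccc1)c1ccccc1 | starting material
11 | methyl (E)-3-methyl-4-oxohex-2-enoate | COC(=O)/C=C(\C)C(=O)CC | intermediate
12 | methyl (E)-7,7,7-trifluoro-3,5-dimethyl-4,6-dioxohept-2-enoate (racemic at C5) | COC(=O)/C=C(\C)C(=O)C(C)C(=O)C(F)(F)F | intermediate
13 | methyl (E)-5-diazo-3-methyl-4-oxohex-2-enoate | COC(=O)/C=C(\C)C(=O)C(C)=[N+]=[N-] | intermediate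
14 | methyl (2E)-3,4-dimethyl-5-oxopenta-2,4-dienoate (vinylketene) | COC(=O)/C=C(\C)C(C)=C=O | intermediate (not isolated)
15 | 4-[(2E)-4-methoxy-4-oxobut-2-en-2-yl]-2,4-dimethyl-3-oxocyclobut-1-en-1-yl 3-chloro-6-methoxy-4-(methoxymethoxy)-2,5-dimethylbenzoate (racemic) | COC(=O)/C=C(\C)C1(C)C(=O)C(C)=C1OC(=O)c1c(C)c(Cl)c(OCOC)c(C)c1OC | intermediate (not isolated)
16 | methyl (2E,4E)-5-{[3-chloro-6-methoxy-4-(methoxymethoxy)-2,5-dimethylbenzoyl]oxy}-3,4,6-trimethyl-7-oxohepta-2,4,6-trienoate (dienylketene, ketene and enoate ends cis across the central double bond) | COC(=O)/C=C(\C)/C(C)=C(OC(=O)c1c(C)c(Cl)c(OCOC)c(C)c1OC)\C(C)=C=O | intermediate (not isolated)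
17 | methyl 4-{[3-chloro-6-methoxy-4-(methoxymethoxy)-2,5-dimethylbenzoyl]oxy}-3,5,6-trimethyl-2-oxocyclohexa-3,5-diene-1-carboxylate (racemic) | COC(=O)C1C(=O)C(C)=C(OC(=O)c2c(C)c(Cl)c(OCOC)c(C)c2OC)C(C)=C1C | intermediate (not isolated)
18 | 3-hydroxy-4-(methoxycarbonyl)-2,5,6-trimethylphenyl 3-chloro-6-methoxy-4-(methoxymethoxy)-2,5-dimethylbenzoate | COC(=O)c1c(C)c(C)c(OC(=O)c2c(C)c(Cl)c(OCOC)c(C)c2OC)c(C)c1O | intermediate
19 | 3-hydroxy-4-(methoxycarbonyl)-2,5,6-trimethylphenyl 3-chloro-4-hydroxy-6-methoxy-2,5-dimethylbenzoate | COC(=O)c1c(C)c(C)c(OC(=O)c2c(C)c(Cl)c(O)c(C)c2OC)c(C)c1O | target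

## Step count and least certain steps

Total step count: 11. Longest linear sequence: 7 steps (steps 1, 2, 3, 4, 6, 10 and 11, from atraric acid). The diazoketone branch has 3 steps (7, 8, 9) and the iodonium salt 1 step (5).

**Step 10 (key step, new method).**
- What may go wrong: capture of the vinylketene by the weakly nucleophilic ynol ester may be too slow, so the ketene is lost to dimerization or to traces of water. The ynol ester may not survive light and heat (acyl shift or hydrolysis). Light may isomerize the E-enoate, after which the ketene can close onto its own ester.
- Fallback (known chemistry): it sets out from 5 and 1 and comes back at 18. Vilsmeier–Haack formylation of 1 (POCl3, DMF) should give methyl 3-formyl-4,6-dihydroxy-2,5-dimethylbenzoate F1. Hydrogenolysis of the aldehyde to a methyl group (H2, Pd on carbon, AcOH) should give methyl 2,4-dihydroxy-3,5,6-trimethylbenzoate F2. Acid 5 is converted under neutral conditions with 1-chloro-N,N,2-trimethylprop-1-en-1-amine into 3-chloro-6-methoxy-4-(methoxymethoxy)-2,5-dimethylbenzoyl chloride F3. The monosodium salt of F2 (NaH, THF) should be acylated on O4, the oxygen not held in the hydrogen bond, to give 18. This is the classical depside esterification and makes steps 5 to 9 unnecessary.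

**Step 6.**
- What may go wrong: the carboxylate may decompose the alkynyliodonium ion instead of adding to its β-carbon, and the ynol ester may hydrolyse during isolation, because it is an activated acyl donor.
- Fallback: it sets out from 5 and comes back at 8. Ligand exchange of two equivalents of 5 with PhI(OAc)2, with removal of acetic acid, should give bis[3-chloro-6-methoxy-4-(methoxymethoxy)-2,5-dimethylbenzoyloxy](phenyl)-λ3-iodane F4. Commercial prop-1-ynyllithium in THF at −78 °C should then give 8 through the alkynyliodonium carboxylate. The second carboxylate is recovered as 5.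

**Step 7.**
- What may go wrong: poor regioselectivity, with the ylide also attacking the propionyl carbonyl, since methyl and ethyl differ little in size. Incomplete E-selectivity is a second possibility.
- Fallback: it does not set out from a numbered compound. It replaces 9 and 10 by commercial pentan-3-one and glyoxylic acid monohydrate and comes back at 11. Acid-catalysed aldol condensation (H3PO4, about 80 °C) of the symmetrical ketone should give (E)-3-methyl-4-oxohex-2-enoic acid F5 with no regiochemical choice. O-Methylation (MeI, KHCO3, DMF) should then give 11.

**Step 4.**
- What may go wrong: incomplete hydrolysis because the two ortho substituents shield the carbonyl, or loss of the acetal on acidification.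
- Fallback: it sets out from 4 and comes back at 5. Reduction with LiAlH4 in THF should give [3-chloro-6-methoxy-4-(methoxymethoxy)-2,5-dimethylphenyl]methanol F6. Oxidation with MnO2 should give 3-chloro-6-methoxy-4-(methoxymethoxy)-2,5-dimethylbenzaldehyde F7. Pinnick oxidation (NaClO2, NaH2PO4, 2-methylbut-2-ene) should give 5 without any attack at the hindered carbonyl by hydroxide.

## Further compounds

F1 | step 10 | methyl 3-formyl-4,6-dihydroxy-2,5-dimethylbenzoate | COC(=O)c1c(C)c(C=O)c(O)c(C)c1O
F2 | step 10 | methyl 2,4-dihydroxy-3,5,6-trimethylbenzoate | COC(=O)c1c(C)c(C)c(O)c(C)c1O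
F3 | step 10 | 3-chloro-6-methoxy-4-(methoxymethoxy)-2,5-dimethylbenzoyl chloride | O=C(Cl)c1c(C)c(Cl)c(OCOC)c(C)c1OC
F4 | step 6 | bis[3-chloro-6-methoxy-4-(methoxymethoxy)-2,5-dimethylbenzoyloxy](phenyl)-λ3-iodane | COCOc1c(C)c(OC)c(C(=O)OI(OC(=O)c2c(C)c(Cl)c(OCOC)c(C)c2OC)c2ccccc2)c(C)c1Cl
F5 | step 7 | (E)-3-methyl-4-oxohex-2-enoic acid | OC(=O)/C=C(\C)C(=O)CC
F6 | step 4 | [3-chloro-6-methoxy-4-(methoxymethoxy)-2,5-dimethylphenyl]methanol | OCc1c(C)c(Cl)c(OCOC)c(C)c1OC
F7 | step 4 | 3-chloro-6-methoxy-4-(methoxymethoxy)-2,5-dimethylbenzaldehyde | O=Cc1c(C)c(Cl)c(OCOC)c(C)c1OC
A1 | alternative 1 | 3-(benzyloxy)-4-(methoxycarbonyl)-2,5,6-trimethylphenyl 2,4-dihydroxy-3,6-dimethylbenzoate | COC(=O)c1c(C)c(C)c(OC(=O)c2c(C)cc(O)c(C)c2O)c(C)c1OCc1ccccc1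
A2 | alternative 1 | 6-(3,5-dioxohexan-2-yl)-2,2-dimethyl-4H-1,3-dioxin-4-one | CC1(C)OC(=O)C=C(O1)C(C)C(=O)CC(C)=O
A3 | alternative 1 | methyl 2-(benzyloxy)-4-hydroxy-3,5,6-trimethylbenzoate | COC(=O)c1c(C)c(C)c(O)c(C)c1OCc1ccccc1
A4 | alternative 1 | 4-methyl-3,5,7-trioxooct-1-en-1-one (acylketene) | CC(=O)CC(=O)C(C)C(=O)C=C=O
A5 | alternative 1 | 3-(benzyloxy)-4-(methoxycarbonyl)-2,5,6-trimethylphenyl 4-methyl-3,5,7-trioxooctanoate | COC(=O)c1c(C)c(C)c(OC(=O)CC(=O)C(C)C(=O)CC(C)=O)c(C)c1OCc1ccccc1
A6 | alternative 2 | methyl 3,5,6-trimethyl-2,4-dioxocyclohexane-1-carboxylate (mixture of stereoisomers) | COC(=O)C1C(C)C(C)C(=O)C(C)C1=O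
A7 | alternative 2 | methyl 3-oxopentanoate | CCC(=O)CC(=O)OC
A8 | alternative 2 | methyl tiglate (methyl (E)-2-methylbut-2-enoate) | C/C=C(\C)C(=O)OC
A9 | alternative 2 | methyl 2,4-dihydroxy-3,5,6-trimethylbenzoate (same compound as F2) | COC(=O)c1c(C)c(C)c(O)c(C)c1O
A10 | alternative 3 | 3-hydroxy-4-(methoxycarbonyl)-2,5,6-trimethylphenyl 4-hydroxy-2-methoxy-3,6-dimethylbenzoate | COC(=O)c1c(C)c(C)c(OC(=O)c2c(C)cc(O)c(C)c2OC)c(C)c1O
A11 | alternative 3 | 3-hydroxy-4-(methoxycarbonyl)-2,5,6-trimethylphenyl but-2-ynoate | CC#CC(=O)Oc1c(C)c(C)c(C(=O)OC)c(O)c1C
A12 | alternative 3 | 1,1-dimethoxy-2-methyl-3-(trimethylsilyloxy)buta-1,3-diene | COC(OC)=C(C)C(=C)O[Si](C)(C)C
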